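A fraction of the charge was my unit. If one activator takes up one substrate at a rate proportional to both, the last substrate reading of a run gives an uptake constant u, which I scaled to a charge of 20 mM.

| flask | substrate | activator | temperature | remark | time |
|---|---|---|---|---|---|
| larch | 20 mM | 12 mM | 90 °C | run made earlier |  |
| oak | 20 mM | 48 mM | 112 °C | run made earlier |  |
| elm | 10 mM | 24 mM | 90 °C | run made earlier |  |
| Sunday's | 20 mM | 24.0 mM | 80 °C |  | 80 min |
| Saturday's | 20 mM | 24.0 mM | 100 °C |  | 80 min |
| Wednesday's | 20 mM | 24.0 mM |  | at 120 °C until 1.0 h, from then on at 80 °C | 80 min |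
| Thursday's | 20 mM | 24.0 mM | 120 °C |  | 80 min |

| run | time / min | ring / % | substrate / % |
|---|---|---|---|
| larch | 6.00 | 0 | 96.7 |
| larch | 12.0 | 0.2 | 93.0 |
| larch | 20.0 | 1.1 | 88.0 |
| larch | 25.0 | 1.0 | 86.8 |
| larch | 30.0 | 0.5 | 84.3 |
| oak | 2.00 | 2.0 | 83.2 |
| oak | 4.00 | 3.4 | 70.5 |
| oak | 6.00 | 7.9 | 59.1 |
| oak | 8.00 | 10.8 | 50.2 |
| oak | 10.0 | 16.7 | 42.6 |
| elm | 6.00 | 0 | 92.8 |
| elm | 12.0 | 0.2 | 86.0 |
| elm | 20.0 | 1.6 | 78.8 |
| elm | 25.0 | 0.7 | 72.7 |
| elm | 30.0 | 2.2 | 69.4 |

(scatter of a reading: 0.5 percentage points)

* the flask that comes out highest in amount of ring, in percent of the substrate charged, or "all alike" when all lie within 1.5 percentage points (Sunday's / Saturday's / Wednesday's / Thursday's / all alike)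
* ring at the end, in percent of the substrate charged, Sunday's
* ring at the end, in percent of the substrate charged, Saturday's
* ring at the end, in percent of the substrate charged, Wednesday's
* ring at the end, in percent of the substrate charged, Thursday's

- a reading or a percentage of ring counts all its forms, free or not
- a reading of substrate is of its free form alone

I had two ways to u at 90 °C. The larch run, at 0.600 equivalents, gave 0.0110 /min. The elm run, at 2.40 equivalents and half the substrate, gave 0.0109 /min. These two lie on opposite sides of one equivalent and still agree, so I trusted the rate law. The oak run gave 0.0414 /min at 112 °C.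

I laid ln u straight in temperature through the larch and oak values, which gave 0.0670 /min at 120 °C, 0.0201 /min at 100 °C and 0.00606 /min at 80 °C.

Substrate is the limiting reagent in the flasks asked about, and every ring holds one substrate, so ring cannot pass the share of the charge no longer free. By this reckoning Thursday's keeps 7.98% free, which gives a ceiling, the share no longer free, of 92.0%. Saturday's ceiling came to 69.5% and Sunday's to 37.9%.

Ring ran behind uptake in the earlier runs. By the readings, ring was 3.18% of the substrate gone in the larch run after 30.0 min, and 29.1% in the oak run after 10.0 min, a run that was hotter but also richer in activator. So I expected ring nearest its ceiling in Thursday's, the hottest flask. Wednesday's ran as Thursday's up to the change at 1.0 h, with a ceiling there of 88.1%. Its uptake constant then dropped about ten times, so I put Thursday's highest.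

The forecast named Thursday's, with 1.8% for Sunday's, 36% for Saturday's, 84% for Wednesday's and 89% for Thursday's, and it held that “Ring growth tracks the integral of the missing mass”.

The flasks gave ring of 2.66% on Sunday's, 35.4% on Saturday's, 73.7% on Wednesday's and 78.6% on Thursday's, so Thursday's stood highest.

    activated form → ring (k = 3.23 × 10⁻⁴ /s, Ea = 128 kJ/mol)
    substrate + activator → activated form (k = 0.0156 /M/s, Ea = 68.0 kJ/mol)
    substrate + ring ⇌ idle adduct, settled at all times (K = 32.0 /M, ΔH = −25.0 kJ/mol)
    substrate + activated form → open dimer (k = 0.00658 /M/s, Ea = 65.0 kJ/mol)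
    (constants at 100 °C)

Thursday's ended with 8.33% free substrate against my 7.98%, and its ring lay 13 percentage points under the ceiling, with 9.16% of the charge in open dimer. The neighbour flask is like Thursday's but charged with 8.0 mM of substrate, which makes 3.00 equiv of activator. With u scaled to that charge, the same reckoning leaves 0.920% free, a ceiling of 99.1%. That neighbour flask held 2.02% free substrate and 3.90% of its charge in open dimer, and its ring reached 92.9%.

(The numbers in the tables come from a simulation for substances that don't exist; noise was put on by code.)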